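Ring names: A is the benzene ring on the alkene and B is its pyran ring (O1, C2, C3, C4, C4a, C8a). C is the benzene ring on the stereocentre and D is its pyran ring.
Cuts: first O1–C2 and C4–C4a in rings B and D, which releases two molecules of 3-methylbut-2-enal. Next the bond from the stereocentre to C6 of ring C, then the bond from the alkene to C6 of ring A.
Enabling feature: rings A and C carry the same pattern, with O1 on C8a para to the chain-bearing C6 and OMe on C7 para to C4a. Each is therefore a 4-substituted 3-methoxyphenol whose only open, unhindered ortho carbon is C4a, and the O1–C8a–C4a unit takes up the C4–C3–C2 unit of the enal.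
Forward order: one arene, 4-bromo-3-methoxyphenol, supplies rings A and C. The chain is joined by a Heck reaction (ring A) and an allyl–aryl coupling (ring C). Both pyran rings arise in the final flask, ring D first and ring B, on the styrene-conjugated arene, last.
Stereochemistry: a CBS reduction sets an R carbinol centre, and an enantiospecific nickel coupling converts it with inversion into the S centre. The E alkene comes from the Heck step and is retained.
Logic: the acid- and borane-sensitive chromene olefins appear only at the end, so no earlier step has to tolerate them.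

Key step: step 8

Remark: the stereocentre of the target is S (ring C aryl > alkenyl > methyl > H), and the nickel coupling in MeCN is taken to run with inversion, as in its known cases.

Step 1
Reactants: 1 4-bromo-3-methoxyphenol
Product: 2 1-bromo-2-methoxy-4-(methoxymethoxy)benzene
Conditions: MOMCl, i-Pr2NEt, CH2Cl2, 0 °C to rt
Reagents that add atoms: chloromethyl methyl ether (MOMCl), COCCl
Why: Base-mediated O-alkylation (Williamson type) turns the phenol into a methoxymethyl acetal that withstands palladium catalysis, borane, n-BuLi and NaOMe, and so masks the oxygen that becomes O1 in both halves.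

Step 2
Reactants: 2 1-bromo-2-methoxy-4-(methoxymethoxy)benzene; 3 but-3-en-2-one
Product: 4 (E)-4-[2-methoxy-4-(methoxymethoxy)phenyl]but-3-en-2-one
Conditions: Pd2(dba)3 (1.5 mol%), [HP(t-Bu)3]BF4 (6 mol%), Cy2NMe, dioxane, 70 °C
Reagents that add atoms: none
Why: In this Mizoroki–Heck reaction the aryl group adds to the unsubstituted alkene terminus and syn β-hydride elimination gives the conjugated E enone, with a bulky electron-rich phosphine chosen because the bromide is electron-rich and ortho-substituted.

Step 3
Reactants: 4 (E)-4-[2-methoxy-4-(methoxymethoxy)phenyl]but-3-en-2-one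
Product: 5 (R,E)-4-[2-methoxy-4-(methoxymethoxy)phenyl]but-3-en-2-ol
Conditions: (S)-Me-CBS oxazaborolidine (0.15 equiv), BH3·SMe2 (0.7 equiv), THF, −30 °C; MeOH, then aqueous work-up
Reagents that add atoms: none
Why: In this Corey–Bakshi–Shibata reduction the ketone binds to the ring boron of the S catalyst with the styryl arm as the large group turned away, so the nitrogen-bound BH3 delivers hydride to the Si face through a six-membered transition state and sets the R carbinol centre by 1,2-reduction.

Step 4
Reactants: 5 (R,E)-4-[2-methoxy-4-(methoxymethoxy)phenyl]but-3-en-2-ol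
Product: 6 (R,E)-4-[2-methoxy-4-(methoxymethoxy)phenyl]but-3-en-2-yl pivalate
Conditions: PivCl, Et3N, DMAP (cat.), CH2Cl2, 0 °C; filtration through Et3N-treated silica
Reagents that add atoms: pivaloyl chloride (PivCl), CC(C)(C)C(=O)Cl
Why: DMAP-catalysed O-acylation leaves the C–O bond of the stereocentre untouched (retention) and installs the leaving group that the nickel coupling needs.

Step 5
Reactants: 2 1-bromo-2-methoxy-4-(methoxymethoxy)benzene
Product: 9 2,4,6-tris[2-methoxy-4-(methoxymethoxy)phenyl]boroxine, via aryllithium 7 (not isolated), via boronic acid 8 (not isolated)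
Conditions: n-BuLi, THF, −78 °C; B(Oi-Pr)3, −78 °C to rt; aq. NH4Cl; toluene, azeotropic removal of water
Reagents that add atoms: triisopropyl borate, CC(C)OB(OC(C)C)OC(C)C; water, O
Why: Bromine–lithium exchange outruns ortho-lithiation at −78 °C, the aryllithium is trapped by the borate (borylation of an organolithium), and mild hydrolysis followed by azeotropic dehydration gives the anhydrous boroxine that the coupling requires.

Step 6
Reactants: 6 (R,E)-4-[2-methoxy-4-(methoxymethoxy)phenyl]but-3-en-2-yl pivalate; 9 2,4,6-tris[2-methoxy-4-(methoxymethoxy)phenyl]boroxine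
Product: 10 (S,E)-1,3-bis[2-methoxy-4-(methoxymethoxy)phenyl]but-1-ene
Conditions: 9 (0.5 equiv), Ni(cod)2 (5 mol%), BnPPh2 (11 mol%), NaOMe (2 equiv), MeCN, rt to 40 °C
Reagents that add atoms: none
Why: In this enantiospecific nickel-catalysed Suzuki–Miyaura-type coupling of a secondary allylic pivalate with an arylboroxine, zerovalent nickel ionises the pivalate anti (open transition state in MeCN) and the aryl group taken from boron is reductively eliminated syn at the methyl-bearing allyl terminus, so the R carbinol centre becomes the S centre with net inversion and the E styrene stays conjugated.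

Step 7
Reactants: 10 (S,E)-1,3-bis[2-methoxy-4-(methoxymethoxy)phenyl]but-1-ene
Product: 11 (S,E)-4,4'-(but-1-ene-1,3-diyl)bis(3-methoxyphenol)
Conditions: NaHSO4·SiO2, CH2Cl2, rt, Ar
Reagents that add atoms: none
Why: Acid-catalysed acetal hydrolysis on a weakly acidic solid cleaves phenolic methoxymethyl ethers at room temperature because phenol is a good leaving group, and the conditions should be too mild to protonate the styrene or ionise the S centre.

Step 8
Reactants: 11 (S,E)-4,4'-(but-1-ene-1,3-diyl)bis(3-methoxyphenol); 12 3-methylbut-2-enal (two molecules enter)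
Product: 17 (S,E)-1,3-bis(7-methoxy-2,2-dimethyl-2H-chromen-6-yl)but-1-ene, via bis-dioxaborin 13 (not isolated), via ring C quinone methide 14 (not isolated), via monochromene dioxaborin 15 (not isolated), via ring A quinone methide 16 (not isolated)
Conditions: 12 (4 equiv), PhB(OH)2 (2.2 equiv), AcOH/toluene 1:10 (0.02 M), reflux, Dean–Stark trap, Ar
Reagents that add atoms: none
Why: Each phenol condenses with PhB(OH)2 to an aryloxyborane that binds the enal and passes its carbonyl carbon to the ortho carbon C4a through a six-membered cyclic transition state, so that five molecules assemble to the bis-dioxaborin 13 with two temporary O–B–O rings, and at reflux each dioxaborin loses PhBO by cycloreversion to a vinylogous ortho-quinone methide (14, later 16) that closes at once. The closest known reaction type is the boronic-acid-templated chromenylation of phenols with α,β-unsaturated aldehydes (a formal [3+3] annulation), which turns 3-methoxyphenol itself into 7-methoxy-2,2-dimethyl-2H-chromene; here it runs at both ends of one molecule and forms two C–C and two C–O bonds in one flask. Rings D and B each close by a thermal disrotatory oxa-6π electrocyclisation that forms O1–C2, and ring D should close first because ring C bears only an sp3 substituent para to O1, whereas in ring A the O1 lone pair that has to expel the boronate is shared with the para styryl group. No stereocentre is created in the product, the C4 centres of the dioxaborins vanish again, and the S centre is not touched because the medium holds no strong acid, base or oxidant. The step needs attack at C4a and not at C8: C4a is para to the methoxy group and unhindered, C8 lies between two oxygen substituents and is shielded by the O-methyl group that the C6 chain turns towards it, and the para position is blocked by the chain. It also needs the quinone methides to cyclise faster than the electron-rich styrene or a second phenol can intercept them, which the unimolecular closure at high dilution secures.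

Compound list
1 | 4-bromo-3-methoxyphenol | COc1cc(O)ccc1Br | starting material
2 | 1-bromo-2-methoxy-4-(methoxymethoxy)benzene | COCOc1ccc(Br)c(OC)c1 | intermediate
3 | but-3-en-2-one | CC(=O)C=C | starting material
4 | (E)-4-[2-methoxy-4-(methoxymethoxy)phenyl]but-3-en-2-one | COCOc1ccc(/C=C/C(C)=O)c(OC)c1 | intermediate
5 | (R,E)-4-[2-methoxy-4-(methoxymethoxy)phenyl]but-3-en-2-ol | COCOc1ccc(/C=C/[C@@H](C)O)c(OC)c1 | intermediate
6 | (R,E)-4-[2-methoxy-4-(methoxymethoxy)phenyl]but-3-en-2-yl pivalate | COCOc1ccc(/C=C/[C@@H](C)OC(=O)C(C)(C)C)c(OC)c1 | intermediate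
7 | [2-methoxy-4-(methoxymethoxy)phenyl]lithium | [Li]c1ccc(OCOC)cc1OC | intermediate
8 | [2-methoxy-4-(methoxymethoxy)phenyl]boronic acid | COCOc1ccc(B(O)O)c(OC)c1 | intermediate
9 | 2,4,6-tris[2-methoxy-4-(methoxymethoxy)phenyl]boroxine | COCOc1ccc(B2OB(c3ccc(OCOC)cc3OC)OB(c3ccc(OCOC)cc3OC)O2)c(OC)c1 | intermediate
10 | (S,E)-1,3-bis[2-methoxy-4-(methoxymethoxy)phenyl]but-1-ene | COCOc1ccc(/C=C/[C@H](C)c2ccc(OCOC)cc2OC)c(OC)c1 | intermediate
11 | (S,E)-4,4'-(but-1-ene-1,3-diyl)bis(3-methoxyphenol) | COc1cc(O)ccc1/C=C/[C@H](C)c1ccc(O)cc1OC | intermediate
12 | 3-methylbut-2-enal | CC(C)=CC=O | starting material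
13 | (S,E)-1,3-bis[7-methoxy-4-(2-methylprop-1-enyl)-2-phenyl-4H-1,3,2-benzodioxaborin-6-yl]but-1-ene, epimers at both C4 centres | COc1cc2OB(c3ccccc3)OC(C=C(C)C)c2cc1/C=C/[C@H](C)c1cc2C(C=C(C)C)OB(c3ccccc3)Oc2cc1OC | intermediate
14 | as 13, but ring C is a 3-methoxy-6-(3-methylbut-2-enylidene)cyclohexa-2,4-dien-1-one bound through its C4 to the S centre, while ring A is still the dioxaborin | COc1cc2OB(c3ccccc3)OC(C=C(C)C)c2cc1/C=C/[C@H](C)C1=CC(=CC=C(C)C)C(=O)C=C1OC | intermediate
15 | (S,E)-butene with 7-methoxy-2,2-dimethyl-2H-chromen-6-yl on the S centre (ring D closed) and the 7-methoxy-4-(2-methylprop-1-enyl)-2-phenyl-4H-1,3,2-benzodioxaborin-6-yl group on the alkene | COc1cc2OB(c3ccccc3)OC(C=C(C)C)c2cc1/C=C/[C@H](C)c1cc2C=CC(C)(C)Oc2cc1OC | intermediate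
16 | as 15, but ring A is a 3-methoxy-6-(3-methylbut-2-enylidene)cyclohexa-2,4-dien-1-one bound through its C4 to the E alkene | COC1=CC(=O)C(=CC=C(C)C)C=C1/C=C/[C@H](C)c1cc2C=CC(C)(C)Oc2cc1OC | intermediate
17 | (S,E)-1,3-bis(7-methoxy-2,2-dimethyl-2H-chromen-6-yl)but-1-ene | COc1cc2c(cc1/C=C/[C@H](C)c1cc3c(cc1OC)OC(C)(C)C=C3)C=CC(C)(C)O2 | target

Total step count: 8. Longest linear sequence: 7 steps (1, 2, 3, 4, 6, 7, 8).

Steps most likely to fail

Step 8. The second annulation may stall, and C–C bond formation may stray to the hindered ortho carbon. The quinone methides may be intercepted by the styrene or by a phenol, and the p-hydroxystyrene unit may oligomerise on long heating in the presence of acid. The fallback separates O–C and C–C bond formation and closes the rings at room temperature by metal catalysis. It sets out from 11. Both phenols are O-alkylated with 3-chloro-3-methylbut-1-yne (CuCl2·2H2O cat., DBU, MeCN, 0 °C) to (S,E)-1,3-bis[2-methoxy-4-(2-methylbut-3-yn-2-yloxy)phenyl]but-1-ene F1. Ph3PAuNTf2 (2 mol%, CH2Cl2, rt) then closes both pyran rings by 6-endo-dig hydroarylation at the carbon para to each methoxy group. This comes back to the route at 17.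

Step 6. Stereochemical fidelity may erode through ionisation of the electron-rich allylic pivalate or through exchange between π-allyl nickel species. Transmetalation of the ortho-methoxy boroxine may also be slow enough for protodeboronation to compete. The fallback sets the stereocentre by catalytic asymmetric conjugate addition instead of transfer from a carbinol. It sets out from 2.
- Aryllithium 7 is acylated with (E)-N-methoxy-N-methylbut-2-enamide (THF, −78 °C) to (E)-1-[2-methoxy-4-(methoxymethoxy)phenyl]but-2-en-1-one F2.
- Hayashi–Miyaura addition of boronic acid 8, now isolated ([Rh(OH)(cod)]2, (R)-BINAP, dioxane/H2O, 40 °C), should follow the usual facial preference of this ligand for E acyclic enones. It should give (S)-1,3-bis[2-methoxy-4-(methoxymethoxy)phenyl]butan-1-one F3.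
- NaBH4 in MeOH gives (3S)-1,3-bis[2-methoxy-4-(methoxymethoxy)phenyl]butan-1-ol F4 as both C1 epimers.
- PPTS-catalysed dehydration in warm toluene is easy because the carbinol sits on a 2,4-dioxygenated arene, and it gives the E alkene. This comes back to the route at 10.

Step 7. The electron-rich styrene may be protonated on the acidic surface and then hydrate or oligomerise. The released formaldehyde may also add back to the activated phenol rings. The fallback replaces protic hydrolysis by a two-stage protecting-group exchange that never exposes the styrene to an acid stronger than water. It sets out from 10. TMSOTf and 2,2'-bipyridyl (MeCN, 0 °C) exchange both acetals for silyl ethers and hold the C1 unit as a pyridinium salt. This gives (S,E)-1,3-bis[2-methoxy-4-(trimethylsilyloxy)phenyl]but-1-ene F5. Water at rt then frees the phenols, which comes back to the route at 11.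

Further compounds
F1 | step 8 | (S,E)-1,3-bis[2-methoxy-4-(2-methylbut-3-yn-2-yloxy)phenyl]but-1-ene | C#CC(C)(C)Oc1ccc(/C=C/[C@H](C)c2ccc(OC(C)(C)C#C)cc2OC)c(OC)c1
F2 | step 6 | (E)-1-[2-methoxy-4-(methoxymethoxy)phenyl]but-2-en-1-one | C/C=C/C(=O)c1ccc(OCOC)cc1OC
F3 | step 6 | (S)-1,3-bis[2-methoxy-4-(methoxymethoxy)phenyl]butan-1-one | COCOc1ccc(C(=O)C[C@H](C)c2ccc(OCOC)cc2OC)c(OC)c1
F4 | step 6 | (3S)-1,3-bis[2-methoxy-4-(methoxymethoxy)phenyl]butan-1-ol, both C1 epimers | COCOc1ccc(C(O)C[C@H](C)c2ccc(OCOC)cc2OC)c(OC)c1
F5 | step 7 | (S,E)-1,3-bis[2-methoxy-4-(trimethylsilyloxy)phenyl]but-1-ene | COc1cc(O[Si](C)(C)C)ccc1/C=C/[C@H](C)c1ccc(O[Si](C)(C)C)cc1OC
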